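**Retrosynthetic overview**

1. Ring numbering used below: C1 (C=O), C2 (allyl-bearing), C3 (CH), C4 (quaternary C–OMe), C5 (C–OMe), C6 (CH); C8 is the side-chain CH(CH3). The last disconnections are the ring bond C1–C2 and the methyl–oxygen bond at C4. They lead back to the 5,5-disubstituted methyl tetronate 17, which carries a (Z)-2-iodopenta-1,4-dienyl group.
2. Enabling feature: the C4 oxygen, C4, the enol-ether unit C5(OMe)=C6 and the C1 carbonyl form the chain O–C4–C5(OMe)=C6–C1(=O). Joining C1 to that oxygen gives a five-membered 4-methoxyfuran-2(5H)-one ring, so the lactone is a masked dienone. A carbanion on C2 can then move the acyl carbon C1 from oxygen to carbon: one operation closes the six-membered ring, makes the ketone, opens the temporary lactone and frees the C4 alkoxide for methylation.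
3. The tetronate comes from a γ-hydroxy ynoate (methanol addition, lactonisation). C4 is set by catalytic enantioselective alkynylation of the β,γ-unsaturated α-keto ester 4, and C8 by iridium-catalysed asymmetric hydrogenation. Ester → alcohol → aldehyde and a (Z)-selective iodo-olefination then attach C3, C2 and the allyl group.
4. Order of ring formation: the arene is bought; the furanone ring (temporary) is formed in step 4; the cyclohexadienone ring is closed last, in step 9.

Key step: step 9

Assumption: the ligand antipode written in step 3 is the one expected to give (R)-C4; the sense of induction on this substrate is to be confirmed in a pilot run, and the antipodal ligand is used if it is reversed. The ligand in step 5 is defined as the enantiomer that gives (S)-C8, with the sense of induction likewise to be established in a pilot run.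

**Route**

Step 1
Reactants: 1 2-oxobutanoic acid; 2 3,4-dimethoxybenzaldehyde
Product: 3 (E)-4-(3,4-dimethoxyphenyl)-3-methyl-2-oxobut-3-enoic acid
Conditions: KOH (2.2 equiv), MeOH/H2O, 0 °C → rt; then aq. HCl to pH 2
Reagents that add atoms: none
Why: Claisen–Schmidt-type crossed aldol condensation in which only the keto acid can enolise (at its CH2) and the aryl aldehyde cannot, so that aldol addition and E1cB dehydration should give the conjugated enone acid as the thermodynamically preferred (E)-alkene (aryl trans to the keto carbonyl).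

Step 2
Reactants: 3 (E)-4-(3,4-dimethoxyphenyl)-3-methyl-2-oxobut-3-enoic acid
Product: 4 methyl (E)-4-(3,4-dimethoxyphenyl)-3-methyl-2-oxobut-3-enoate
Conditions: MeOH, H2SO4 (5 mol %), 60 °C
Reagents that add atoms: methanol, CO
Why: Fischer esterification, which turns the acid into a vicinal keto ester able to bind a Lewis-acidic catalyst through both carbonyl groups in step 3; no stereocentre is involved.

Step 3
Reactants: 4 methyl (E)-4-(3,4-dimethoxyphenyl)-3-methyl-2-oxobut-3-enoate; 5 methyl prop-2-ynoate
Product: 7 dimethyl (4R)-4-[(1E)-1-(3,4-dimethoxyphenyl)prop-1-en-2-yl]-4-hydroxypent-2-ynedioate, via zinc acetylide 6 (not isolated)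
Conditions: 5 (2.5 equiv), ZnMe2 (3 equiv), (S,S)-ProPhenol (10 mol %), Ph3PO (20 mol %), toluene, 0 °C; aq. NH4Cl
Reagents that add atoms: none
Why: Catalytic enantioselective alkynylation of an α-keto ester, in which the zinc acetylide 6 adds 1,2 to the keto carbonyl held by two-point binding of the vicinal dicarbonyl to the dinuclear zinc–ProPhenol complex, so that the chiral pocket selects one enantiotopic face and sets the later ring carbon C4 as (R), while the amine-free conditions tolerate the propiolate and disfavour 1,4-addition.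

Step 4
Reactants: 7 dimethyl (4R)-4-[(1E)-1-(3,4-dimethoxyphenyl)prop-1-en-2-yl]-4-hydroxypent-2-ynedioate
Product: 9 methyl (2R)-2-[(1E)-1-(3,4-dimethoxyphenyl)prop-1-en-2-yl]-3-methoxy-5-oxo-2,5-dihydrofuran-2-carboxylate, via methoxy enoate 8 (not isolated)
Conditions: NaOMe (0.2 equiv), MeOH, 0 °C → rt
Reagents that add atoms: methanol, CO
Why: Oxa-Michael addition of methoxide to the β-carbon of the ynoate, equilibration of the β-methoxy enoate by reversible addition–elimination and 5-exo-trig lactonisation of the tertiary hydroxyl on the (E)-isomer 8 (the classical tetronate synthesis from γ-hydroxy ynoates) should give the 4-methoxyfuranone, with C4 untouched and its oxygen now the ring oxygen.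

Step 5
Reactants: 9 methyl (2R)-2-[(1E)-1-(3,4-dimethoxyphenyl)prop-1-en-2-yl]-3-methoxy-5-oxo-2,5-dihydrofuran-2-carboxylate
Product: 10 methyl (2R)-2-[(2S)-1-(3,4-dimethoxyphenyl)propan-2-yl]-3-methoxy-5-oxo-2,5-dihydrofuran-2-carboxylate
Conditions: H2 (50 bar), [Ir(cod)(tBu-PHOX)]B[3,5-(CF3)2C6H3]4 (2 mol %, ligand of the appropriate handedness), CH2Cl2, rt
Reagents that add atoms: none
Why: Iridium–phosphinooxazoline-catalysed asymmetric hydrogenation of an (E)-trisubstituted aryl alkene, which needs no coordinating group, should leave the electron-poor vinylogous-carbonate alkene of the tetronate and both carbonyl groups untouched, and sets C8 as (S) through the ligand (catalyst control over the small bias of the neighbouring quaternary carbon).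

Step 6
Reactants: 10 methyl (2R)-2-[(2S)-1-(3,4-dimethoxyphenyl)propan-2-yl]-3-methoxy-5-oxo-2,5-dihydrofuran-2-carboxylate
Product: 11 (5S)-5-[(2S)-1-(3,4-dimethoxyphenyl)propan-2-yl]-5-(hydroxymethyl)-4-methoxyfuran-2(5H)-one
Conditions: NaBH4 (2 equiv), MeOH, 0 °C → rt
Reagents that add atoms: none
Why: Chemoselective borohydride reduction, in which the ester on the oxygen-bearing quaternary carbon is activated by its α-acyloxy group whereas the lactone carbonyl is a deactivated vinylogous carbonate and should survive; no stereocentre is touched (the descriptor at C4 changes only through the priority rules).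

Step 7
Reactants: 11 (5S)-5-[(2S)-1-(3,4-dimethoxyphenyl)propan-2-yl]-5-(hydroxymethyl)-4-methoxyfuran-2(5H)-one
Product: 12 (2R)-2-[(2S)-1-(3,4-dimethoxyphenyl)propan-2-yl]-3-methoxy-5-oxo-2,5-dihydrofuran-2-carbaldehyde
Conditions: Dess–Martin periodinane (1.3 equiv), CH2Cl2, 0 °C → rt
Reagents that add atoms: none
Why: Dess–Martin oxidation of a neopentyl-type primary alcohol under neutral conditions, giving an aldehyde that cannot enolise or epimerise because its α-carbon is quaternary.

Step 8
Reactants: 12 (2R)-2-[(2S)-1-(3,4-dimethoxyphenyl)propan-2-yl]-3-methoxy-5-oxo-2,5-dihydrofuran-2-carbaldehyde; 13 (but-3-en-1-yl)triphenylphosphonium bromide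
Product: 17 (5S)-5-[(2S)-1-(3,4-dimethoxyphenyl)propan-2-yl]-5-[(1Z)-2-iodopenta-1,4-dien-1-yl]-4-methoxyfuran-2(5H)-one, via ylide 14 (not isolated), via iodophosphonium iodide 15 (not isolated), via iodo ylide 16 (not isolated)
Conditions: 13 (1.5 equiv), nBuLi, THF, 0 °C; I2, −78 °C; NaN(SiMe3)2, −20 °C; then 12, DMPU, −78 → −20 °C
Reagents that add atoms: iodine, II
Why: Stork–Zhao-type Wittig olefination with an α-iodo ylide, in which the non-stabilised ylide 16 reacts under kinetic control with the non-enolisable aldehyde at low temperature to give the (Z)-vinyl iodide (iodine cis to C4), while the lactone is not attacked at this temperature.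

Step 9
Reactants: 17 (5S)-5-[(2S)-1-(3,4-dimethoxyphenyl)propan-2-yl]-5-[(1Z)-2-iodopenta-1,4-dien-1-yl]-4-methoxyfuran-2(5H)-one
Product: 21 (4S)-4-[(2S)-1-(3,4-dimethoxyphenyl)propan-2-yl]-4,5-dimethoxy-2-(prop-2-en-1-yl)cyclohexa-2,5-dien-1-one, via vinyllithium 18 (not isolated), via bridged alkoxide 19 (not isolated), via lithium alkoxide 20 (not isolated)
Conditions: tBuLi (2.1 equiv), THF/Et2O/pentane (4:1:1), −100 °C → −78 °C; then MeOTf (3 equiv), −78 → 0 °C
Reagents that add atoms: methyl trifluoromethanesulfonate, COS(=O)(=O)C(F)(F)F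
Why: Iodine–lithium exchange at −100 °C is faster than addition of tBuLi to the lactone and retains the alkene geometry, so vinyllithium 18 carries its carbanion on C2 cis to C4 and above the lactone carbonyl C1. The carbanion adds to C1 (6-exo-trig for the new carbocycle C1–C6, 5-exo-trig through the ring oxygen) to give the strained 7-oxabicyclo[2.2.1]heptadienolate 19, which collapses by cleavage of the C1–O bond to the 4-oxidocyclohexa-2,5-dienone 20; MeOTf then alkylates this lithium alkoxide on oxygen. The closest known reaction types are the Parham cyclisation of aryl- and vinyllithiums onto esters and lactones, the anionic 1,4-O→C acyl migration, and the bridged acyl-transfer step of the Hauser–Kraus annulation. No stereocentre is created in the product: only the acyl C–O bond breaks and never a bond to C4, so the configuration set in step 3 is carried over unchanged, and the bridgehead C1 of 19 is transient. The step needs halogen–metal exchange to win over carbonyl addition (secured by the iodide, −100 °C and a second equivalent of tBuLi that destroys tert-butyl iodide) and needs the carbanion to reach C1 (secured by the (Z)-geometry from step 8). The two ring oxygens cannot be interchanged, because the C5 methoxy group has been in place since step 4 and C1 becomes a ketone only here.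

**Compound list**

1 | 2-oxobutanoic acid | CCC(=O)C(=O)O | starting material
2 | 3,4-dimethoxybenzaldehyde | COc1ccc(C=O)cc1OC | starting material
3 | (E)-4-(3,4-dimethoxyphenyl)-3-methyl-2-oxobut-3-enoic acid | OC(=O)C(=O)/C(C)=C/c1ccc(OC)c(OC)c1 | intermediate
4 | methyl (E)-4-(3,4-dimethoxyphenyl)-3-methyl-2-oxobut-3-enoate | COC(=O)C(=O)/C(C)=C/c1ccc(OC)c(OC)c1 | intermediate
5 | methyl prop-2-ynoate | C#CC(=O)OC | starting material
6 | methyl 3-(methylzincio)prop-2-ynoate (zinc acetylide) | C[Zn]C#CC(=O)OC | intermediate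
7 | dimethyl (4R)-4-[(1E)-1-(3,4-dimethoxyphenyl)prop-1-en-2-yl]-4-hydroxypent-2-ynedioate | COC(=O)[C@@](O)(/C(C)=C/c1ccc(OC)c(OC)c1)C#CC(=O)OC | intermediate
8 | dimethyl (2E,4R)-4-[(1E)-1-(3,4-dimethoxyphenyl)prop-1-en-2-yl]-4-hydroxy-3-methoxypent-2-enedioate | COC(=O)/C=C(OC)\[C@@](O)(C(=O)OC)/C(C)=C/c1ccc(OC)c(OC)c1 | intermediate
9 | methyl (2R)-2-[(1E)-1-(3,4-dimethoxyphenyl)prop-1-en-2-yl]-3-methoxy-5-oxo-2,5-dihydrofuran-2-carboxylate | COC(=O)[C@]1(/C(C)=C/c2ccc(OC)c(OC)c2)OC(=O)C=C1OC | intermediate
10 | methyl (2R)-2-[(2S)-1-(3,4-dimethoxyphenyl)propan-2-yl]-3-methoxy-5-oxo-2,5-dihydrofuran-2-carboxylate | COC(=O)[C@]1([C@@H](C)Cc2ccc(OC)c(OC)c2)OC(=O)C=C1OC | intermediate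
11 | (5S)-5-[(2S)-1-(3,4-dimethoxyphenyl)propan-2-yl]-5-(hydroxymethyl)-4-methoxyfuran-2(5H)-one | OC[C@]1([C@@H](C)Cc2ccc(OC)c(OC)c2)OC(=O)C=C1OC | intermediate
12 | (2R)-2-[(2S)-1-(3,4-dimethoxyphenyl)propan-2-yl]-3-methoxy-5-oxo-2,5-dihydrofuran-2-carbaldehyde | O=C[C@]1([C@@H](C)Cc2ccc(OC)c(OC)c2)OC(=O)C=C1OC | intermediate
13 | (but-3-en-1-yl)triphenylphosphonium bromide | [Br-].C=CCC[P+](c1ccccc1)(c1ccccc1)c1ccccc1 | starting material
14 | (but-3-en-1-ylidene)triphenylphosphorane | C=CCC=P(c1ccccc1)(c1ccccc1)c1ccccc1 | intermediate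
15 | (1-iodobut-3-en-1-yl)triphenylphosphonium iodide (racemic at the iodine-bearing carbon) | [I-].C=CCC(I)[P+](c1ccccc1)(c1ccccc1)c1ccccc1 | intermediate
16 | (1-iodobut-3-en-1-ylidene)triphenylphosphorane | C=CCC(I)=P(c1ccccc1)(c1ccccc1)c1ccccc1 | intermediate
17 | (5S)-5-[(2S)-1-(3,4-dimethoxyphenyl)propan-2-yl]-5-[(1Z)-2-iodopenta-1,4-dien-1-yl]-4-methoxyfuran-2(5H)-one | C=CC/C(I)=C/[C@]1([C@@H](C)Cc2ccc(OC)c(OC)c2)OC(=O)C=C1OC | intermediate
18 | [(1E)-1-{(2S)-2-[(2S)-1-(3,4-dimethoxyphenyl)propan-2-yl]-3-methoxy-5-oxo-2,5-dihydrofuran-2-yl}penta-1,4-dien-2-yl]lithium | C=CC/C([Li])=C/[C@]1([C@@H](C)Cc2ccc(OC)c(OC)c2)OC(=O)C=C1OC | intermediate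
19 | lithium (1S,4S)-4-[(2S)-1-(3,4-dimethoxyphenyl)propan-2-yl]-5-methoxy-2-(prop-2-en-1-yl)-7-oxabicyclo[2.2.1]hepta-2,5-dien-1-olate | [Li]O[C@@]12O[C@@]([C@@H](C)Cc3ccc(OC)c(OC)c3)(C=C1CC=C)C(OC)=C2 | intermediate
20 | lithium (1S)-1-[(2S)-1-(3,4-dimethoxyphenyl)propan-2-yl]-2-methoxy-4-oxo-5-(prop-2-en-1-yl)cyclohexa-2,5-dien-1-olate | C=CCC1=C[C@@](O[Li])([C@@H](C)Cc2ccc(OC)c(OC)c2)C(OC)=CC1=O | intermediate
21 | (4S)-4-[(2S)-1-(3,4-dimethoxyphenyl)propan-2-yl]-4,5-dimethoxy-2-(prop-2-en-1-yl)cyclohexa-2,5-dien-1-one | C=CCC1=C[C@@](OC)([C@@H](C)Cc2ccc(OC)c(OC)c2)C(OC)=CC1=O | target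

**Count and risks**

Total step count: 9. Longest linear sequence: 9 steps (from 1 and 2 to 21).

The three steps most likely to fail:

Step 9 (key step). The transannular acyl transfer passes through a strained bridged alkoxide; if it is slow, the vinyllithium may be protonated or tBuLi may add to the lactone. Fallback (ring closed by olefination instead of acyl transfer): the route is left at alcohol 11. Lithiated diethyl but-3-en-1-ylphosphonate (3 equiv, nBuLi, THF, −78 °C) should open the lactone at C1 to the keto phosphonate diol F1. Dess–Martin oxidation of the primary hydroxyl should give the keto phosphonate aldehyde F2. LiCl/DBU in MeCN should then close the ring by intramolecular Horner–Wadsworth–Emmons olefination to the quinol F3. Methylation of the tertiary hydroxyl (MeI, Ag2O) rejoins the route at 21.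

Step 3. The alkynylation may suffer from methyl transfer from ZnMe2 to the activated keto group, from oligomerisation of the propiolate, or from weak facial discrimination. Fallback (other alkyne, carboxylation later): the route is left at 4. Zn(OTf)2/Et3N with a chiral β-amino alcohol ligand and trimethylsilylacetylene, the alkyne class with direct precedent on α-keto esters, should give the silyl alkyne F4. K2CO3/MeOH should remove silicon to give the terminal alkyne F5. LiN(SiMe3)2 (2.2 equiv) and ClCO2Me should give the carbonate ynoate F6. Under the conditions of step 4 (NaOMe, MeOH) F6 should lose its carbonate, pass through 7 and 8 in the flask, and rejoin the route at 9.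

Step 5. The trisubstituted alkene next to the quaternary carbon may turn over slowly, or the catalyst may be mismatched with the existing stereocentre and give poor facial selectivity. Fallback (directing group instead of pure catalyst control, order of steps reversed): the route is left at 9. NaBH4/MeOH should give the unsaturated primary alcohol F7. Its homoallylic hydroxyl can bind Ru(OAc)2[(S)-BINAP] (H2, MeOH) for a hydroxyl-directed asymmetric hydrogenation that sets C8 and rejoins the route at 11.

Further compounds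
F1 | step 9 | diethyl [(3E,5S)-5-[(2S)-1-(3,4-dimethoxyphenyl)propan-2-yl]-5,6-dihydroxy-4-methoxy-2-oxo-1-(prop-2-en-1-yl)hex-3-en-1-yl]phosphonate (both epimers at the phosphorus-bearing carbon) | C=CCC(P(=O)(OCC)OCC)C(=O)/C=C(OC)\[C@@](O)(CO)[C@@H](C)Cc1ccc(OC)c(OC)c1
F2 | step 9 | diethyl [(3E,5R)-5-[(2S)-1-(3,4-dimethoxyphenyl)propan-2-yl]-5-hydroxy-4-methoxy-2,6-dioxo-1-(prop-2-en-1-yl)hex-3-en-1-yl]phosphonate (both epimers at the phosphorus-bearing carbon) | C=CCC(P(=O)(OCC)OCC)C(=O)/C=C(OC)\[C@@](O)(C=O)[C@@H](C)Cc1ccc(OC)c(OC)c1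
F3 | step 9 | (4S)-4-[(2S)-1-(3,4-dimethoxyphenyl)propan-2-yl]-4-hydroxy-5-methoxy-2-(prop-2-en-1-yl)cyclohexa-2,5-dien-1-one | C=CCC1=C[C@@](O)([C@@H](C)Cc2ccc(OC)c(OC)c2)C(OC)=CC1=O
F4 | step 3 | methyl (2R,3E)-4-(3,4-dimethoxyphenyl)-2-hydroxy-3-methyl-2-[(trimethylsilyl)ethynyl]but-3-enoate | COC(=O)[C@@](O)(/C(C)=C/c1ccc(OC)c(OC)c1)C#C[Si](C)(C)C
F5 | step 3 | methyl (2S,3E)-4-(3,4-dimethoxyphenyl)-2-ethynyl-2-hydroxy-3-methylbut-3-enoate | COC(=O)[C@@](O)(/C(C)=C/c1ccc(OC)c(OC)c1)C#C
F6 | step 3 | dimethyl (4R)-4-[(1E)-1-(3,4-dimethoxyphenyl)prop-1-en-2-yl]-4-[(methoxycarbonyl)oxy]pent-2-ynedioate | COC(=O)[C@@](OC(=O)OC)(/C(C)=C/c1ccc(OC)c(OC)c1)C#CC(=O)OC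
F7 | step 5 | (5S)-5-[(1E)-1-(3,4-dimethoxyphenyl)prop-1-en-2-yl]-5-(hydroxymethyl)-4-methoxyfuran-2(5H)-one | OC[C@]1(/C(C)=C/c2ccc(OC)c(OC)c2)OC(=O)C=C1OC
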